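## Retrosynthetic overview

1. Target ⇒ global ester methanolysis of a fully protected allylic acetate; the isopropenyl C=C comes from dehydration of a tertiary carbinol at C3', and C2' is never touched.
2. C8–C1' (key disconnection) ⇒ an 8-iodoflavone and a chiral terminal epoxide, joined by a visible-light nickel/photoredox reductive coupling.
3. Epoxide fragment ⇒ methyl (R)-glycidate plus two equivalents of MeMgCl; the only stereocentre is bought.
4. 8-Iodoflavone ⇒ apigenin by tris-O-alkylation and C8 iodination.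
5. Rings: none is built. Rings A, B and C are bought in apigenin; the oxirane of the glycidate is carried through and opened in the coupling.

Assumption: methyl (R)-glycidate (commercial, made on scale from L-serine) is taken as the inexpensive chiral starting material; POM below means pivaloyloxymethyl, CH2OC(=O)C(CH3)3.

## Route

Step 1
Reactants: 1 apigenin
Product: 2 5,7,4'-tris-O-(pivaloyloxymethyl)apigenin
Conditions: ClCH2OPiv (4 equiv), Cs2CO3 (4.5 equiv), NaI (0.5 equiv), DMF, 0 → 40 °C, 16 h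
Reagents that add atoms: chloromethyl pivalate, CC(C)(C)C(=O)OCCl
Why: Exhaustive Williamson O-alkylation (in situ Finkelstein activation to the iodomethyl ester) caps all three phenols, the chelated 5-OH included, as base-labile acetal esters that still activate ring A for electrophilic substitution; no stereocentre is involved.

Step 2
Reactants: 2 5,7,4'-tris-O-(pivaloyloxymethyl)apigenin
Product: 3 8-iodo-5,7,4'-tris-O-(pivaloyloxymethyl)apigenin
Conditions: NIS (1.15 equiv), CF3CO2H (0.2 equiv), MeCN, 0 °C → rt, dark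
Reagents that add atoms: N-iodosuccinimide, O=C1CCC(=O)N1I
Why: Electrophilic aromatic iodination of a 5,7-dialkoxyflavone goes to C8, which is activated by three oxygens and flanked by only one bulky ether, whereas C6 sits between two and ring B is far less electron-rich.

Step 3
Reactants: 4 methyl (R)-glycidate
Product: 6 2-[(2R)-oxiran-2-yl]propan-2-ol, via epoxy ketone 5 (not isolated)
Conditions: MeMgCl (2.3 equiv), THF, −78 → −40 °C; then Na2SO4·10H2O, filter, distil
Reagents that add atoms: methylmagnesium chloride, C[Mg]Cl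
Why: Double Grignard addition to the activated ester is much faster at low temperature than any opening of the oxirane (chloride rather than bromide reagent limits halohydrin formation), and the stereocentre bought in 4 is retained because no bond to it is broken.

Step 4
Reactants: 3 8-iodo-5,7,4'-tris-O-(pivaloyloxymethyl)apigenin; 6 2-[(2R)-oxiran-2-yl]propan-2-ol (2.5 equiv)
Product: 8 8-[(2R)-2,3-dihydroxy-3-methylbutyl]-5,7,4'-tris-O-(pivaloyloxymethyl)apigenin, via iodohydrin 7 (not isolated)
Conditions: NiBr2·glyme (10 mol%), 4,4'-di-tert-butyl-2,2'-bipyridine (12 mol%), 4CzIPN (2,4,5,6-tetra(carbazol-9-yl)isophthalonitrile, 2 mol%), NaI (0.5 equiv), Et3N·HCl (1 equiv), Et3N (3 equiv), DMA, 450 nm LEDs, 25 °C, 24 h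
Reagents that add atoms: none
Why: Proposed new method: visible-light nickel/organophotoredox reductive arylation of a terminal epoxide through an iodide relay, applied to two partner classes on which it has not been shown (a di-ortho-oxygenated 8-iodochromone and an oxirane carrying a free tertiary carbinol); iodide with Et3NH+ opens 6 only at its unhindered CH2 to give iodohydrin 7, zerovalent nickel inserts into the C8–I bond of 3, photoreduced 4CzIPN (regenerated by Et3N) keeps nickel reduced, monovalent nickel abstracts iodine from 7, the primary C1' radical is captured by the arylnickel and trivalent nickel reductively eliminates the C8–C1' bond, while C2' (beta to the radical, no bond to it broken, re-closure of 7 only returns 6) keeps the configuration bought in 4; no titanium co-catalyst is used, so the flavone carbonyl meets no ketyl-forming reductant and opening at the substituted carbon is avoided; closest known reaction type: nickel-catalysed cross-electrophile coupling of simple aryl iodides with terminal aliphatic epoxides via in situ halohydrins.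

Step 5
Reactants: 8 8-[(2R)-2,3-dihydroxy-3-methylbutyl]-5,7,4'-tris-O-(pivaloyloxymethyl)apigenin
Product: 10 8-[(2R)-2-acetoxy-3-methylbut-3-en-1-yl]-5,7,4'-tris-O-(pivaloyloxymethyl)apigenin, via secondary acetate 9 (not isolated)
Conditions: Ac2O (1.3 equiv), DMAP (5 mol%), pyridine, 0 °C, 2 h; then SOCl2 (3 equiv), −15 → 0 °C, 1 h
Reagents that add atoms: acetic anhydride, CC(=O)OC(C)=O
Why: DMAP-catalysed acetylation takes only the secondary hydroxyl, and SOCl2/pyridine dehydration (E2 of the tertiary chlorosulfite) then removes one of six methyl hydrogens rather than the single acetoxy-deactivated C2'–H, giving the isopropenyl group with C2' unchanged because none of its bonds is broken.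

Step 6
Reactants: 10 8-[(2R)-2-acetoxy-3-methylbut-3-en-1-yl]-5,7,4'-tris-O-(pivaloyloxymethyl)apigenin
Product: 11 8-[(2R)-2-hydroxy-3-methylbut-3-en-1-yl]apigenin (CNP0315675.1)
Conditions: K2CO3 (5 equiv), MeOH (0.02 M), Ar, 0 °C → rt, 3 h; then 1 M HCl to pH 5
Reagents that add atoms: none
Why: Base-mediated transesterification with methanol cleaves the acetate and the three pivalates, the freed hemiacetals collapse to the phenols and formaldehyde (kept dilute and cold), and the allylic alcohol, the 1,1-disubstituted alkene and the stereocentre are inert to these conditions.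

## Compound list

1 | apigenin (5,7-dihydroxy-2-(4-hydroxyphenyl)-4H-chromen-4-one) | O=c1cc(-c2ccc(O)cc2)oc2cc(O)cc(O)c12 | starting material
2 | 5,7,4'-tris-O-(pivaloyloxymethyl)apigenin | O=c1cc(-c2ccc(OCOC(=O)C(C)(C)C)cc2)oc2cc(OCOC(=O)C(C)(C)C)cc(OCOC(=O)C(C)(C)C)c12 | intermediate
3 | 8-iodo-5,7,4'-tris-O-(pivaloyloxymethyl)apigenin | O=c1cc(-c2ccc(OCOC(=O)C(C)(C)C)cc2)oc2c(I)c(OCOC(=O)C(C)(C)C)cc(OCOC(=O)C(C)(C)C)c12 | intermediate
4 | methyl (2R)-oxirane-2-carboxylate (methyl (R)-glycidate) | COC(=O)[C@H]1CO1 | starting material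
5 | 1-[(2R)-oxiran-2-yl]ethan-1-one (epoxy ketone, formed in the flask) | CC(=O)[C@H]1CO1 | intermediate
6 | 2-[(2R)-oxiran-2-yl]propan-2-ol | CC(C)(O)[C@H]1CO1 | intermediate
7 | (2S)-1-iodo-3-methylbutane-2,3-diol (iodohydrin, formed in the flask) | CC(C)(O)[C@H](O)CI | intermediate
8 | 8-[(2R)-2,3-dihydroxy-3-methylbutyl]-5,7,4'-tris-O-(pivaloyloxymethyl)apigenin | CC(C)(O)[C@H](O)Cc1c(OCOC(=O)C(C)(C)C)cc(OCOC(=O)C(C)(C)C)c2c(=O)cc(-c3ccc(OCOC(=O)C(C)(C)C)cc3)oc12 | intermediate
9 | 8-[(2R)-2-acetoxy-3-hydroxy-3-methylbutyl]-5,7,4'-tris-O-(pivaloyloxymethyl)apigenin (secondary acetate, formed in the flask) | CC(C)(O)[C@H](OC(C)=O)Cc1c(OCOC(=O)C(C)(C)C)cc(OCOC(=O)C(C)(C)C)c2c(=O)cc(-c3ccc(OCOC(=O)C(C)(C)C)cc3)oc12 | intermediate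
10 | 8-[(2R)-2-acetoxy-3-methylbut-3-en-1-yl]-5,7,4'-tris-O-(pivaloyloxymethyl)apigenin | C=C(C)[C@H](OC(C)=O)Cc1c(OCOC(=O)C(C)(C)C)cc(OCOC(=O)C(C)(C)C)c2c(=O)cc(-c3ccc(OCOC(=O)C(C)(C)C)cc3)oc12 | intermediate
11 | 8-[(2R)-2-hydroxy-3-methylbut-3-en-1-yl]apigenin (CNP0315675.1) | C=C(C)[C@H](O)Cc1c(O)cc(O)c2c(=O)cc(-c3ccc(O)cc3)oc12 | target

## Step count and risk

Total steps: 6 (step 5 is a one-pot, two-stage operation). Longest linear sequence: 5 (steps 1, 2, 4, 5, 6 from apigenin); the epoxide branch is step 3 alone.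

Steps most likely to fail:

**Step 4 (the proposed new coupling).** The likely failures are hydrodeiodination of 3 by the amine reductant and slow radical capture at the di-ortho-substituted arylnickel. The fallback uses known chemistry, sets out from 3 and 6 and comes back at 8. Epoxide 6 is opened with LiI/AcOH (THF, 0 °C) to iodohydrin 7, here isolated, and protected with 2,2-dimethoxypropane/PPTS as the acetonide (4S)-4-(iodomethyl)-2,2,5,5-tetramethyl-1,3-dioxolane F1. Iodide 3 is converted by direct insertion of zinc dust with LiCl (THF, 40 °C) into the arylzinc iodide F2. A nickel-catalysed Negishi coupling of F2 with the primary alkyl iodide F1 (Ni(acac)2 10 mol%, 4-fluorostyrene 20 mol%, THF/NMP, −10 °C → rt) gives the coupled acetonide 8-{[(4R)-2,2,5,5-tetramethyl-1,3-dioxolan-4-yl]methyl}-5,7,4'-tris-O-(pivaloyloxymethyl)apigenin F3. Hydrolysis with 80% aqueous AcOH at 40 °C, which the POM ethers tolerate, gives 8.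

**Step 5 (regioselective dehydration in one pot).** The likely failures are enol acetate or tertiary chloride formation, or acetoxonium participation. The fallback goes through the epoxide, sets out from 8 and comes back at 11. Diol 8 is mesylated at the secondary hydroxyl (MsCl, Et3N, CH2Cl2, −20 °C) to 8-[(2R)-3-hydroxy-2-(methanesulfonyloxy)-3-methylbutyl]-5,7,4'-tris-O-(pivaloyloxymethyl)apigenin F4. DBU (MeCN, 40 °C) closes it, with inversion at C2', to 8-{[(2S)-3,3-dimethyloxiran-2-yl]methyl}-5,7,4'-tris-O-(pivaloyloxymethyl)apigenin F5. The trivalent titanium reagent Cp2TiCl (from Cp2TiCl2 and Mn dust, THF, rt) opens the oxirane at the tertiary carbon, and loss of a methyl hydrogen gives 8-[(2S)-2-hydroxy-3-methylbut-3-en-1-yl]-5,7,4'-tris-O-(pivaloyloxymethyl)apigenin F6. A Mitsunobu esterification (4-nitrobenzoic acid, PPh3, DIAD, THF, 0 °C) inverts C2' back to R in 8-[(2R)-3-methyl-2-(4-nitrobenzoyloxy)but-3-en-1-yl]-5,7,4'-tris-O-(pivaloyloxymethyl)apigenin F7. The conditions of step 6 then give 11.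

**Step 3 (Grignard addition in the presence of the oxirane).** The likely failures are halide opening of the oxirane, Payne-type isomerisation of the alkoxide, and loss of the volatile, water-soluble product. The fallback masks the oxirane during the addition, sets out from 4 and comes back at 6. Ester 4 is opened at C3 with HCl (2 M in Et2O, 0 °C) to methyl (2S)-3-chloro-2-hydroxypropanoate F8. MeMgCl (3.3 equiv, THF, −40 → 0 °C) gives (2S)-1-chloro-3-methylbutane-2,3-diol F9. Ring closure by the secondary alkoxide with powdered KOH in Et2O at 0 °C (non-aqueous, C2 untouched) returns 6.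

## Further compounds

F1 | step 4 | (4S)-4-(iodomethyl)-2,2,5,5-tetramethyl-1,3-dioxolane | CC1(C)OC(C)(C)O[C@@H]1CI
F2 | step 4 | [5,7-bis(pivaloyloxymethoxy)-2-(4-(pivaloyloxymethoxy)phenyl)-4-oxo-4H-chromen-8-yl]zinc iodide | O=c1cc(-c2ccc(OCOC(=O)C(C)(C)C)cc2)oc2c([Zn]I)c(OCOC(=O)C(C)(C)C)cc(OCOC(=O)C(C)(C)C)c12
F3 | step 4 | 8-{[(4R)-2,2,5,5-tetramethyl-1,3-dioxolan-4-yl]methyl}-5,7,4'-tris-O-(pivaloyloxymethyl)apigenin | CC1(C)OC(C)(C)O[C@@H]1Cc1c(OCOC(=O)C(C)(C)C)cc(OCOC(=O)C(C)(C)C)c2c(=O)cc(-c3ccc(OCOC(=O)C(C)(C)C)cc3)oc12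
F4 | step 5 | 8-[(2R)-3-hydroxy-2-(methanesulfonyloxy)-3-methylbutyl]-5,7,4'-tris-O-(pivaloyloxymethyl)apigenin | CC(C)(O)[C@H](OS(C)(=O)=O)Cc1c(OCOC(=O)C(C)(C)C)cc(OCOC(=O)C(C)(C)C)c2c(=O)cc(-c3ccc(OCOC(=O)C(C)(C)C)cc3)oc12
F5 | step 5 | 8-{[(2S)-3,3-dimethyloxiran-2-yl]methyl}-5,7,4'-tris-O-(pivaloyloxymethyl)apigenin | CC1(C)O[C@H]1Cc1c(OCOC(=O)C(C)(C)C)cc(OCOC(=O)C(C)(C)C)c2c(=O)cc(-c3ccc(OCOC(=O)C(C)(C)C)cc3)oc12
F6 | step 5 | 8-[(2S)-2-hydroxy-3-methylbut-3-en-1-yl]-5,7,4'-tris-O-(pivaloyloxymethyl)apigenin | C=C(C)[C@@H](O)Cc1c(OCOC(=O)C(C)(C)C)cc(OCOC(=O)C(C)(C)C)c2c(=O)cc(-c3ccc(OCOC(=O)C(C)(C)C)cc3)oc12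
F7 | step 5 | 8-[(2R)-3-methyl-2-(4-nitrobenzoyloxy)but-3-en-1-yl]-5,7,4'-tris-O-(pivaloyloxymethyl)apigenin | C=C(C)[C@H](OC(=O)c1ccc(cc1)[N+](=O)[O-])Cc1c(OCOC(=O)C(C)(C)C)cc(OCOC(=O)C(C)(C)C)c2c(=O)cc(-c3ccc(OCOC(=O)C(C)(C)C)cc3)oc12
F8 | step 3 | methyl (2S)-3-chloro-2-hydroxypropanoate | COC(=O)[C@H](O)CCl
F9 | step 3 | (2S)-1-chloro-3-methylbutane-2,3-diol | CC(C)(O)[C@H](O)CCl
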